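**Remark:** the trivial name is read as the structure encoded by the SMILES, 8-prenylkaempferol 7-methyl ether. The geometry at C1 of diene 8 is of no consequence because C1 becomes an aromatic carbon; 8 is written as the (1Z,3Z) isomer.

## Analysis of the target

Compound 26 is a flavonol: a 4H-chromen-4-one (benzo ring A fused to pyranone ring C) carrying a 4-hydroxyphenyl ring B at C2 and a hydroxyl at C3. It has no stereocentre, and its only non-aromatic C=C bond, the trisubstituted alkene of the prenyl chain, has no geometry, so the whole problem is one of regiochemistry. Ring A is pentasubstituted: C4a bears the C4 carbonyl, C5 a hydroxyl hydrogen-bonded to that carbonyl, C6 a hydrogen, C7 a methoxy group, C8 the prenyl group and C8a the ring oxygen O1. The sensitive groups are the prenyl alkene (acid can add to it, hydrogenolysis would saturate it, electrophilic oxidants and halogens attack it), the easily oxidised enolic 3-hydroxyl, and three phenols of different acidity. The difficulty sits in ring A: in a phloroglucinol-derived ring C6 and C8, and the oxygens on C5 and C7, are nearly equivalent, so prenylating only C8 and methylating only O7 by substitution chemistry costs protecting-group steps and separations. The strategy rests on the fact that C5 and C7 carry oxygen in a 1,3-relationship, C8 carries carbon and C4a carries the acyl carbon. The unit C5–C6–C7–C8 is therefore a 1,3-dioxygenated diene with the prenyl chain on its terminus, and C4a–C8a is an acyl alkyne. If that alkyne carries bromine on C8a, cycloaddition and aromatisation deliver ring A with every substituent placed and with the site of the later O1–C8a bond marked.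

## Retrosynthetic reasoning

Target 26 differs from 25 only by two methoxymethyl acetals, on O3 and O4'. Cutting these two O–C bonds last keeps the enolic 3-hydroxyl and the ring-B phenol masked through every basic and copper-mediated step, and one mild acid solvolysis ends the synthesis. The forward step must cleave two acetals without adding acid to the prenyl alkene. This is realistic because C8 has no free phenol beside it (C7 is methylated, C8a is the ring oxygen), so acid-induced chroman formation is structurally excluded.

In 25 the bond O1–C8a is cut, which opens ring C to the 1,3-diketone 24 with bromine on C8a. Diketone 24 has two oxygens that could close a pyranone: the enol oxygen of the aroyl group and the C5 hydroxyl. A halogen on C8a decides which ring carbon receives oxygen, so the C5 hydroxyl needs neither protection nor differentiation from a second phenol. The forward reaction is an intramolecular copper-catalysed aryl ether formation from the diketone enolate.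

Diketone 24 is cut at C2–C3, the bond between the central carbon bearing the acetal oxygen and the ring-B carbonyl. The bond is formed by intramolecular delivery: the aroyl group is first placed on the C5 oxygen (ester 23, from phenol 19 and acid 22) and then shifted to the α-carbon of the ketone by base. This uses the free C5 hydroxyl that the key step provides, guarantees C-acylation over O-acylation of the enolate, and returns the C5 hydroxyl free. Acid 22 goes back to 20 by acetal protection through 21.

Phenol 19 contains the complete ring A. Two ring bonds are cut, C8–C8a and C4a–C5. This divides 19 into diene 8 (C5, C6, C7 and C8 with both oxygens and the prenyl chain) and bromoynone 16 (C4a, C8a, the C4 carbonyl and C3 with its protected oxygen). Ring A is thus made rather than functionalised: five substituents are set in one step, O5 and O7 are differentiated by construction (one emerges as a hydroxyl, the other as a methyl ether), and regiochemistry follows from the polarity of the two partners. The forward reaction has to give cycloadduct 17, aromatise it to silyl ether 18 by loss of the C5 methoxy group with the C8 hydrogen, and free phenol 19.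

Diene 8 is the O-silyl ketene acetal of enol ether 6, reached by γ-deprotonation through dienolate 7. Enol ether 6 is the methyl enol ether of β-keto ester 4 (through ketal 5). In 4 the bond between the acetoacetate γ-carbon and the prenyl CH2 is cut, which leads through dianion 3 to 1 and 2.

Bromoynone 16 is cut at C–Br back to silyl alkyne 15. The silyl group guards the alkyne terminus during assembly and is exchanged for bromine last, because 16 is the least stable compound of the route. In 15 the bond between the carbonyl carbon and the alkyne is cut to Weinreb amide 11 and alkyne 12 (through 13 and 14). Amide 11 comes from 9 through 10.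

## Alternatives that were turned down

**Alternative 1:** Ring C is cut at C3–C4 and O1–C2, giving 2-hydroxy-4,6-dimethoxy-3-prenylbenzaldehyde A1 and the aroyl sulfoxonium ylide A2. In the forward step [Cp*RhCl2]2 with AgSbF6 (trivalent rhodium) would activate the formyl C–H bond of A1, insert the carbene derived from A2, and cyclodehydrate to 4'-benzyloxy-5,7-dimethoxy-8-prenylflavone A3.
- For it: ring C is closed in a single catalytic, convergent step from two simple partners. On this point it is stronger than the chosen route, which needs three steps (esterification, acyl shift, copper closure).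
- Against it, A3 is a flavone with hydrogen at C3. The flavonol oxygen would have to be introduced afterwards by enolate or epoxide oxidation on a molecule that carries an oxidisable prenyl alkene.
- O5 arrives as a methyl ether and must be cleaved selectively. The benzyl group cannot be removed by hydrogenolysis without saturating the prenyl chain, so a Lewis acid would have to do both and would endanger the alkene.
- The ring-A regiochemistry problem is only moved into the preparation of A1, and a cationic rhodium/silver system has to tolerate an alkene.
- The chosen strategy offers in its place the C3 oxygen carried from the start, a free 5-hydroxyl without demethylation, and a ring-A pattern fixed by cycloaddition.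

**Alternative 2:** Ring A is cut at C8–C8a, C6–C7 and C4a–C8a, giving 3-ethoxycyclobut-2-en-1-one A4 and the alkynyl ether 1-methoxy-5-methylhex-4-en-1-yne A5. On heating, A4 opens to a vinylketene that adds to A5; the new cyclobutenone opens again and closes by six-electron electrocyclisation to 5-ethoxy-3-methoxy-2-prenylphenol A6.
- For it: three ring bonds form without any reagent and the regiochemistry of ynol ether addition is dependable. It equals the chosen route in making ring A from acyclic pieces and is stronger in that neither partner is as labile as a bromoynone.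
- Against it, A6 lacks the C4a acyl carbon. A later acylation must be directed to C4a and not to C6, which lies between two ether oxygens, so the regiochemical question returns.
- O5 is an ethyl ether that needs a selective cleavage, and ring C with its C3 oxygen still has to be built in several steps.
- A5 is a sensitive reagent whose prenyl alkene could intercept the ketene.
- The chosen cycloaddition installs the acyl group, the O5/O7 differentiation and the C8a handle in the same step.

**Alternative 3:** Ring C is cut at C3–C4 and O1–C8a, giving the α-alkoxy ketone A7 and 2-fluoro-4,6-dimethoxy-3-prenylbenzoyl chloride A8. The lithium enolate of A7 would be acylated by A8, and the resulting diketone enolate would displace fluoride on heating with K2CO3 to give 5,7-dimethoxy-3,4'-bis(methoxymethoxy)-8-prenylflavone A9.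
- For it: this is the most convergent route to ring C, needs no transition metal, and brings the C3 oxygen with it. On convergence and on the ring-C closure it is as strong as or stronger than the chosen route.
- Against it, A8 is a pentasubstituted arene whose pattern must be made by substitution chemistry on a fluorodimethoxybenzene. That is the very ring-A problem identified above.
- A9 carries O5 as a methyl ether, so a selective peri-demethylation with a Lewis acid is needed beside the prenyl alkene.
- The chosen strategy instead sets the ring-A pattern in one step from acyclic precursors and delivers O5 as a free hydroxyl.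

Key step: step 8

## Route

**Step 1**
Reactants: 1 methyl acetoacetate; 2 prenyl bromide (1-bromo-3-methylbut-2-ene)
Product: 4 methyl 7-methyl-3-oxooct-6-enoate, via sodium lithium dianion 3 (not isolated)
Conditions: NaH, THF, 0 °C; n-BuLi, 0 °C; then 2, 0 °C → rt; 1 M HCl, 0 °C
Reagents that add atoms: none
Why: Acetoacetate dianion alkylation: the second deprotonation creates the more reactive terminal carbanion, which displaces bromide from the primary allylic halide (SN2), so the chain grows only at the γ-carbon.

**Step 2**
Reactants: 4 methyl 7-methyl-3-oxooct-6-enoate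
Product: 6 methyl (E)-3-methoxy-7-methylocta-2,6-dienoate, via dimethyl ketal 5 (not isolated)
Conditions: HC(OMe)3, TsOH·H2O (cat.), MeOH, rt → 50 °C; Et3N; distillation
Reagents that add atoms: trimethyl orthoformate, COC(OC)OC
Why: Acid-catalysed ketalisation followed by loss of MeOH gives the conjugated β-methoxy enoate, the standard enol etherification of β-keto esters; the E isomer (methoxy trans to the ester) is the thermodynamic product, and catalytic sulfonic acid at this temperature should leave the trisubstituted alkene untouched.

**Step 3**
Reactants: 6 methyl (E)-3-methoxy-7-methylocta-2,6-dienoate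
Product: 8 (1Z,3Z)-1,3-dimethoxy-7-methyl-1-(trimethylsilyloxy)octa-1,3,6-triene, via lithium dienolate 7 (not isolated)
Conditions: LiN(iPr)2, THF, −78 °C; Me3SiCl, −78 °C → rt; pentane, filtration under Ar; used crude
Reagents that add atoms: chlorotrimethylsilane, C[Si](C)(C)Cl
Why: Kinetic γ-deprotonation of a β-alkoxy enoate (the γ-CH2 lies cis to the coordinating ester) and O-silylation of the vinylogous ester enolate is the established preparation of 1-alkoxy-1-silyloxy-3-alkoxy dienes; the chain at C4 is expected trans to C2 (3Z), the arrangement that allows the s-cis conformer.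

**Step 4**
Reactants: 9 methyl glycolate
Product: 10 methyl 2-(methoxymethoxy)acetate
Conditions: MOMCl, iPr2NEt, CH2Cl2, 0 °C → rt
Reagents that add atoms: chloromethyl methyl ether, COCCl
Why: O-alkylation of the primary alcohol by the α-chloro ether under amine base; the ester is inert.

**Step 5**
Reactants: 10 methyl 2-(methoxymethoxy)acetate
Product: 11 N-methoxy-2-(methoxymethoxy)-N-methylacetamide
Conditions: MeNHOMe·HCl, iPrMgCl, THF, −20 °C → 0 °C
Reagents that add atoms: N,O-dimethylhydroxylamine hydrochloride, CNOC.Cl
Why: Weinreb amide formation by direct aminolysis of the ester with the chloromagnesium amide; the α-alkoxy group accelerates acyl substitution and the acetal is stable to the Grignard base.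

**Step 6**
Reactants: 11 N-methoxy-2-(methoxymethoxy)-N-methylacetamide; 12 ethynyltrimethylsilane
Product: 15 1-(methoxymethoxy)-4-(trimethylsilyl)but-3-yn-2-one, via lithium trimethylsilylacetylide 13 (not isolated), via tetrahedral lithium chelate 14 (not isolated)
Conditions: 12, n-BuLi, THF, −78 °C; then 11, −78 → 0 °C; AcOH, −78 °C
Reagents that add atoms: none
Why: Weinreb ketone synthesis: the acetylide adds once and the N-methoxy-chelated adduct survives until the quench, so no tertiary alcohol can form.

**Step 7**
Reactants: 15 1-(methoxymethoxy)-4-(trimethylsilyl)but-3-yn-2-one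
Product: 16 4-bromo-1-(methoxymethoxy)but-3-yn-2-one
Conditions: NBS, AgNO3 (cat.), acetone, rt, dark; short silica plug; used at once
Reagents that add atoms: N-bromosuccinimide, O=C1CCC(=O)N1Br
Why: Silver-catalysed bromodesilylation of an alkynylsilane: monovalent silver activates the C–Si bond as a silver acetylide, which NBS brominates; the conditions are neutral, so neither the ynone nor the acetal is attacked.

**Step 8**
Reactants: 8 (1Z,3Z)-1,3-dimethoxy-7-methyl-1-(trimethylsilyloxy)octa-1,3,6-triene; 16 4-bromo-1-(methoxymethoxy)but-3-yn-2-one
Product: 19 1-[2-bromo-6-hydroxy-4-methoxy-3-(3-methylbut-2-en-1-yl)phenyl]-2-(methoxymethoxy)ethan-1-one, via cyclohexa-1,4-diene cycloadduct 17 (not isolated), via aryl trimethylsilyl ether 18 (not isolated)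
Conditions: 8 (1.5 equiv), PhMe, −20 °C → rt; then 0.5 M aq. HCl, THF, 0 °C
Reagents that add atoms: none
Why: The ketene-acetal diene 8 and bromoynone 16 should combine in a normal-electron-demand [4+2] cycloaddition, probably asynchronous, in which the bond from the diene terminus C4 (future C8) to the bromine-bearing β-carbon (future C8a) runs ahead of the bond from C1 (future C5) to the acyl-bearing α-carbon (future C4a). The closest known reaction type is the Diels–Alder addition of 1-alkoxy-1-silyloxy-3-alkoxy dienes to acetylenic ketones and esters with aromatisation to resorcinol derivatives, and 3-bromopropiolates are established dienophiles of the same polarity. Ring A is closed by the intermolecular cycloaddition itself, both ring bonds (C8–C8a and C4a–C5) forming suprafacially on the s-cis diene. Cycloadduct 17 is a 1,4-cyclohexadiene with a mixed silyl methyl ketal at C5 and a hydrogen at C8; 1,4-elimination of MeOH, driven by aromatisation, gives silyl ether 18, and cold dilute acid frees phenol 19 without touching the alkyl acetal. The two sp3 centres of 17 are both erased, so no stereocontrol is required. The only selectivity needed is regiochemical and is fixed by matched polarity: the largest HOMO coefficient of 8 lies on the alkylated terminus C4 and the largest LUMO coefficient of 16 on the β-carbon, so prenyl ends ortho to bromine and the ketene-acetal carbon ortho to the acyl group. The isolated electron-rich alkene of the prenyl chain does not compete, and low temperature in a non-polar solvent is chosen to favour ring closure over loss of bromide from a zwitterionic adduct.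

**Step 9**
Reactants: 20 4-hydroxybenzoic acid
Product: 22 4-(methoxymethoxy)benzoic acid, via bis-acetal ester 21 (not isolated)
Conditions: MOMCl (2.5 equiv), iPr2NEt, CH2Cl2, 0 °C → rt; then LiOH, THF/MeOH/H2O, rt; 1 M HCl to pH 4, 0 °C
Reagents that add atoms: chloromethyl methyl ether, COCCl
Why: Both acidic hydroxyls are alkylated, and saponification then cleaves only the methoxymethyl ester, since aryl acetals are stable to hydroxide.

**Step 10**
Reactants: 19 1-[2-bromo-6-hydroxy-4-methoxy-3-(3-methylbut-2-en-1-yl)phenyl]-2-(methoxymethoxy)ethan-1-one; 22 4-(methoxymethoxy)benzoic acid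
Product: 23 3-bromo-5-methoxy-2-[(methoxymethoxy)acetyl]-4-(3-methylbut-2-en-1-yl)phenyl 4-(methoxymethoxy)benzoate
Conditions: EDC·HCl, DMAP, CH2Cl2, 0 °C → rt
Reagents that add atoms: none
Why: Steglich esterification; acyl transfer through the acylpyridinium overcomes the hydrogen-bonded ortho-acyl phenol, and the neutral conditions avoid an acid chloride that would endanger the aryl acetal.

**Step 11**
Reactants: 23 3-bromo-5-methoxy-2-[(methoxymethoxy)acetyl]-4-(3-methylbut-2-en-1-yl)phenyl 4-(methoxymethoxy)benzoate
Product: 24 1-[2-bromo-6-hydroxy-4-methoxy-3-(3-methylbut-2-en-1-yl)phenyl]-2-(methoxymethoxy)-3-[4-(methoxymethoxy)phenyl]propane-1,3-dione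
Conditions: KOtBu, THF, 0 °C → rt; AcOH
Reagents that add atoms: none
Why: Baker–Venkataraman rearrangement: the ketone enolate attacks the neighbouring aryl ester through a six-membered transition state and releases the phenoxide, and formation of the stable diketonate drives the acyl shift to carbon; C2 of the dione is enolisable and is flattened in the next step.

**Step 12**
Reactants: 24 1-[2-bromo-6-hydroxy-4-methoxy-3-(3-methylbut-2-en-1-yl)phenyl]-2-(methoxymethoxy)-3-[4-(methoxymethoxy)phenyl]propane-1,3-dione
Product: 25 5-hydroxy-7-methoxy-3-(methoxymethoxy)-2-[4-(methoxymethoxy)phenyl]-8-(3-methylbut-2-en-1-yl)-4H-chromen-4-one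
Conditions: CuI (20 mol %), 1,10-phenanthroline (40 mol %), Cs2CO3, DMF, 80 °C, Ar
Reagents that add atoms: none
Why: Intramolecular Ullmann-type O-arylation, known for 1-(2-bromoaryl)-1,3-diketones giving flavones: the diketonate binds monovalent copper, the ortho C8a–Br bond adds oxidatively and C–O reductive elimination closes the pyranone; the competing addition of the C5 phenoxide to the aroyl carbonyl gives only a hemiketal that reverts under base.

**Step 13**
Reactants: 25 5-hydroxy-7-methoxy-3-(methoxymethoxy)-2-[4-(methoxymethoxy)phenyl]-8-(3-methylbut-2-en-1-yl)-4H-chromen-4-one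
Product: 26 3,5-dihydroxy-2-(4-hydroxyphenyl)-7-methoxy-8-(3-methylbut-2-en-1-yl)-4H-chromen-4-one
Conditions: HCl (1.25 M in MeOH), 0 °C → rt
Reagents that add atoms: none
Why: Acid-catalysed acetal exchange with methanol frees the enolic and the phenolic oxygen; the prenyl group has no free ortho phenol to cyclise onto, and dilute acid at room temperature should not add to the trisubstituted alkene.

## Compound list

1 | methyl acetoacetate | COC(=O)CC(C)=O | starting material
2 | prenyl bromide (1-bromo-3-methylbut-2-ene) | CC(C)=CCBr | starting material
3 | sodium lithium dianion of methyl acetoacetate | C=C([O-])C=C([O-])OC.[Li+].[Na+] | intermediate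
4 | methyl 7-methyl-3-oxooct-6-enoate | COC(=O)CC(=O)CCC=C(C)C | intermediate
5 | methyl 3,3-dimethoxy-7-methyloct-6-enoate | COC(=O)CC(OC)(OC)CCC=C(C)C | intermediate
6 | methyl (E)-3-methoxy-7-methylocta-2,6-dienoate | COC(=O)/C=C(/OC)CCC=C(C)C | intermediate
7 | lithium dienolate of 6 (γ-deprotonated) | [Li+].CO/C([O-])=C/C(OC)=C/CC=C(C)C | intermediate
8 | (1Z,3Z)-1,3-dimethoxy-7-methyl-1-(trimethylsilyloxy)octa-1,3,6-triene | CO/C(O[Si](C)(C)C)=C/C(OC)=C/CC=C(C)C | intermediate
9 | methyl glycolate | COC(=O)CO | starting material
10 | methyl 2-(methoxymethoxy)acetate | COCOCC(=O)OC | intermediate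
11 | N-methoxy-2-(methoxymethoxy)-N-methylacetamide | COCOCC(=O)N(C)OC | intermediate
12 | ethynyltrimethylsilane | C#C[Si](C)(C)C | starting material
13 | lithium (trimethylsilyl)acetylide | [Li+].[C-]#C[Si](C)(C)C | intermediate
14 | lithium 1-[methoxy(methyl)amino]-1-[(methoxymethoxy)methyl]-3-(trimethylsilyl)prop-2-yn-1-olate (racemic) | [Li+].COCOCC([O-])(C#C[Si](C)(C)C)N(C)OC | intermediate
15 | 1-(methoxymethoxy)-4-(trimethylsilyl)but-3-yn-2-one | COCOCC(=O)C#C[Si](C)(C)C | intermediate
16 | 4-bromo-1-(methoxymethoxy)but-3-yn-2-one | COCOCC(=O)C#CBr | intermediate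
17 | 1-[2-bromo-4,6-dimethoxy-3-(3-methylbut-2-en-1-yl)-6-(trimethylsilyloxy)cyclohexa-1,4-dien-1-yl]-2-(methoxymethoxy)ethan-1-one (racemic mixture of diastereomers; both sp3 centres are lost on aromatisation) | COCOCC(=O)C1=C(Br)C(CC=C(C)C)C(OC)=CC1(OC)O[Si](C)(C)C | intermediate
18 | 1-[2-bromo-4-methoxy-3-(3-methylbut-2-en-1-yl)-6-(trimethylsilyloxy)phenyl]-2-(methoxymethoxy)ethan-1-one | COCOCC(=O)c1c(O[Si](C)(C)C)cc(OC)c(CC=C(C)C)c1Br | intermediate
19 | 1-[2-bromo-6-hydroxy-4-methoxy-3-(3-methylbut-2-en-1-yl)phenyl]-2-(methoxymethoxy)ethan-1-one | COCOCC(=O)c1c(O)cc(OC)c(CC=C(C)C)c1Br | intermediate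
20 | 4-hydroxybenzoic acid | O=C(O)c1ccc(O)cc1 | starting material
21 | methoxymethyl 4-(methoxymethoxy)benzoate | COCOC(=O)c1ccc(OCOC)cc1 | intermediate
22 | 4-(methoxymethoxy)benzoic acid | COCOc1ccc(C(=O)O)cc1 | intermediate
23 | 3-bromo-5-methoxy-2-[(methoxymethoxy)acetyl]-4-(3-methylbut-2-en-1-yl)phenyl 4-(methoxymethoxy)benzoate | COCOCC(=O)c1c(OC(=O)c2ccc(OCOC)cc2)cc(OC)c(CC=C(C)C)c1Br | intermediate
24 | 1-[2-bromo-6-hydroxy-4-methoxy-3-(3-methylbut-2-en-1-yl)phenyl]-2-(methoxymethoxy)-3-[4-(methoxymethoxy)phenyl]propane-1,3-dione (racemic at C2, enolisable) | COCOC(C(=O)c1ccc(OCOC)cc1)C(=O)c1c(O)cc(OC)c(CC=C(C)C)c1Br | intermediate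
25 | 5-hydroxy-7-methoxy-3-(methoxymethoxy)-2-[4-(methoxymethoxy)phenyl]-8-(3-methylbut-2-en-1-yl)-4H-chromen-4-one | COCOc1ccc(-c2oc3c(CC=C(C)C)c(OC)cc(O)c3c(=O)c2OCOC)cc1 | intermediate
26 | 3,5-dihydroxy-2-(4-hydroxyphenyl)-7-methoxy-8-(3-methylbut-2-en-1-yl)-4H-chromen-4-one | COc1cc(O)c2c(=O)c(O)c(-c3ccc(O)cc3)oc2c1CC=C(C)C | target

## Step count and least certain steps

Total: 13 steps. Longest linear sequence: 9 steps (9 → 10 → 11 → 15 → 16 → 19 → 23 → 24 → 25 → 26; steps 4–8 and 10–13).

**Step 8 (key step).** Three things could go wrong.
- The diene terminus could add to the bromine-bearing carbon and the resulting allenolate could expel bromide instead of closing the ring, which amounts to substitution at the alkynyl carbon.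
- The bromoynone could oligomerise before it is consumed.
- The mixed ketal could aromatise by losing the silyloxy group instead of the methoxy group, which would leave O5 methylated.

All three follow from a leaving group on the β-carbon and a labile electrophile. The fallback replaces bromine by tin during ring formation and sets out from 11 and 8. Addition of lithium (tributylstannyl)acetylide (from ethynyltributylstannane and LiN(iPr)2) to 11 should give 1-(methoxymethoxy)-4-(tributylstannyl)but-3-yn-2-one F1, an ynone with no leaving group on its β-carbon. Cycloaddition of F1 with 8 in toluene (rt → 60 °C) under the same ketone-controlled regiochemistry, followed by K2CO3 in MeOH, should give 1-[6-hydroxy-4-methoxy-3-(3-methylbut-2-en-1-yl)-2-(tributylstannyl)phenyl]-2-(methoxymethoxy)ethan-1-one F2. Iodine in CH2Cl2 at 0 °C exchanges tin for iodine at the ipso carbon far faster than it attacks C6 or the alkene and gives 1-[6-hydroxy-2-iodo-4-methoxy-3-(3-methylbut-2-en-1-yl)phenyl]-2-(methoxymethoxy)ethan-1-one F3, the iodo analogue of 19. F3 is esterified with 22 as in step 10 to 3-iodo-5-methoxy-2-[(methoxymethoxy)acetyl]-4-(3-methylbut-2-en-1-yl)phenyl 4-(methoxymethoxy)benzoate F4, and rearranged as in step 11 to 1-[6-hydroxy-2-iodo-4-methoxy-3-(3-methylbut-2-en-1-yl)phenyl]-2-(methoxymethoxy)-3-[4-(methoxymethoxy)phenyl]propane-1,3-dione F5. Copper-catalysed closure of F5 as in step 12 returns to the route at 25.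

**Step 12.** The pyranone could close through the C5 oxygen (addition of the phenoxide to the aroyl carbonyl, then dehydration on heating), which would put the ring oxygen on the wrong side of ring A. Oxidative addition at the doubly ortho-substituted, electron-rich C8a–Br bond could also be slow enough to let that pathway through. The fallback removes the competing nucleophile and sets out from 19. Alkylation with MOMCl and iPr2NEt should give 1-[2-bromo-4-methoxy-6-(methoxymethoxy)-3-(3-methylbut-2-en-1-yl)phenyl]-2-(methoxymethoxy)ethan-1-one F6. Acid 22 is activated with carbonyldiimidazole to (1H-imidazol-1-yl)[4-(methoxymethoxy)phenyl]methanone F7. The lithium enolate of F6 (LiN(SiMe3)2, THF, −78 °C) is C-acylated by F7 to 1-[2-bromo-4-methoxy-6-(methoxymethoxy)-3-(3-methylbut-2-en-1-yl)phenyl]-2-(methoxymethoxy)-3-[4-(methoxymethoxy)phenyl]propane-1,3-dione F8. Closure with CuI and Cs2CO3 can then occur only at C8a and gives 7-methoxy-3,5-bis(methoxymethoxy)-2-[4-(methoxymethoxy)phenyl]-8-(3-methylbut-2-en-1-yl)-4H-chromen-4-one F9. The conditions of step 13 remove all three acetals and return to the route at 26.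

**Step 7.** Bromodesilylation of an electron-poor silyl ynone may be sluggish, and the bromoynone may decompose on concentration or on silica. The fallback does the halogenation at the alcohol oxidation level and sets out from 15. Luche reduction (NaBH4, CeCl3·7H2O, MeOH, −20 °C) should give racemic 1-(methoxymethoxy)-4-(trimethylsilyl)but-3-yn-2-ol F10. NBS with catalytic AgNO3 in acetone converts it to racemic 4-bromo-1-(methoxymethoxy)but-3-yn-2-ol F11, a robust compound that can be purified and stored. Oxidation with MnO2 in CH2Cl2 returns to the route at 16, which is filtered and taken straight into step 8.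

**Step 3.** Deprotonation may give part of the (3E)-diene, whose chain points into the diene and blocks cycloaddition, or partial C-silylation; either lowers the amount of reactive diene.

## Further compounds

F1 | step 8 | 1-(methoxymethoxy)-4-(tributylstannyl)but-3-yn-2-one | CCCC[Sn](CCCC)(CCCC)C#CC(=O)COCOC
F2 | step 8 | 1-[6-hydroxy-4-methoxy-3-(3-methylbut-2-en-1-yl)-2-(tributylstannyl)phenyl]-2-(methoxymethoxy)ethan-1-one | COCOCC(=O)c1c(O)cc(OC)c(CC=C(C)C)c1[Sn](CCCC)(CCCC)CCCC
F3 | step 8 | 1-[6-hydroxy-2-iodo-4-methoxy-3-(3-methylbut-2-en-1-yl)phenyl]-2-(methoxymethoxy)ethan-1-one | COCOCC(=O)c1c(O)cc(OC)c(CC=C(C)C)c1I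
F4 | step 8 | 3-iodo-5-methoxy-2-[(methoxymethoxy)acetyl]-4-(3-methylbut-2-en-1-yl)phenyl 4-(methoxymethoxy)benzoate | COCOCC(=O)c1c(OC(=O)c2ccc(OCOC)cc2)cc(OC)c(CC=C(C)C)c1I
F5 | step 8 | 1-[6-hydroxy-2-iodo-4-methoxy-3-(3-methylbut-2-en-1-yl)phenyl]-2-(methoxymethoxy)-3-[4-(methoxymethoxy)phenyl]propane-1,3-dione (racemic at C2, enolisable) | COCOC(C(=O)c1ccc(OCOC)cc1)C(=O)c1c(O)cc(OC)c(CC=C(C)C)c1I
F6 | step 12 | 1-[2-bromo-4-methoxy-6-(methoxymethoxy)-3-(3-methylbut-2-en-1-yl)phenyl]-2-(methoxymethoxy)ethan-1-one | COCOCC(=O)c1c(OCOC)cc(OC)c(CC=C(C)C)c1Br
F7 | step 12 | (1H-imidazol-1-yl)[4-(methoxymethoxy)phenyl]methanone | COCOc1ccc(C(=O)n2ccnc2)cc1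
F8 | step 12 | 1-[2-bromo-4-methoxy-6-(methoxymethoxy)-3-(3-methylbut-2-en-1-yl)phenyl]-2-(methoxymethoxy)-3-[4-(methoxymethoxy)phenyl]propane-1,3-dione (racemic at C2, enolisable) | COCOC(C(=O)c1ccc(OCOC)cc1)C(=O)c1c(OCOC)cc(OC)c(CC=C(C)C)c1Br
F9 | step 12 | 7-methoxy-3,5-bis(methoxymethoxy)-2-[4-(methoxymethoxy)phenyl]-8-(3-methylbut-2-en-1-yl)-4H-chromen-4-one | COCOc1ccc(-c2oc3c(CC=C(C)C)c(OC)cc(OCOC)c3c(=O)c2OCOC)cc1
F10 | step 7 | 1-(methoxymethoxy)-4-(trimethylsilyl)but-3-yn-2-ol (racemic) | COCOCC(O)C#C[Si](C)(C)C
F11 | step 7 | 4-bromo-1-(methoxymethoxy)but-3-yn-2-ol (racemic) | COCOCC(O)C#CBr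
A1 | alternative 1 | 2-hydroxy-4,6-dimethoxy-3-(3-methylbut-2-en-1-yl)benzaldehyde | COc1cc(OC)c(C=O)c(O)c1CC=C(C)C
A2 | alternative 1 | 1-[4-(benzyloxy)phenyl]-2-[dimethyl(oxo)-λ6-sulfanylidene]ethan-1-one | CS(C)(=O)=CC(=O)c1ccc(OCc2ccccc2)cc1
A3 | alternative 1 | 4'-benzyloxy-5,7-dimethoxy-8-prenylflavone | COc1cc(OC)c2c(=O)cc(-c3ccc(OCc4ccccc4)cc3)oc2c1CC=C(C)C
A4 | alternative 2 | 3-ethoxycyclobut-2-en-1-one | CCOC1=CC(=O)C1
A5 | alternative 2 | 1-methoxy-5-methylhex-4-en-1-yne | COC#CCC=C(C)C
A6 | alternative 2 | 5-ethoxy-3-methoxy-2-(3-methylbut-2-en-1-yl)phenol | COc1cc(OCC)cc(O)c1CC=C(C)C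
A7 | alternative 3 | 2-(methoxymethoxy)-1-[4-(methoxymethoxy)phenyl]ethan-1-one | COCOCC(=O)c1ccc(OCOC)cc1
A8 | alternative 3 | 2-fluoro-4,6-dimethoxy-3-(3-methylbut-2-en-1-yl)benzoyl chloride | COc1cc(OC)c(C(=O)Cl)c(F)c1CC=C(C)C
A9 | alternative 3 | 5,7-dimethoxy-3,4'-bis(methoxymethoxy)-8-prenylflavone | COCOc1c(-c2ccc(OCOC)cc2)oc2c(CC=C(C)C)c(OC)cc(OC)c2c1=O
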